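Assumption: the target is planar and achiral (no stereocentre, no stereogenic axis), so the SMILES defines a single compound and no enantioselective step is needed.

## Retrosynthetic overview
1. Target 4 is opened at N1–C2 and C3–Br in one operation. This gives enol ether 2 plus a Br+ source, with the OMe group as a built-in leaving group.
2. Enol ether 2 is cut at C2=C3 by olefination, giving 2-amino-3,5-dibromobenzaldehyde 1 and a methoxymethylidene ylide.
3. The benzene ring is bought with both aryl bromines (future C5 and C7) in place. The pyrrole ring is the only ring formed, and it is formed in the last step.

## Route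

Step 1
Reactants: 1 2-amino-3,5-dibromobenzaldehyde
Product: 2 2,4-dibromo-6-(2-methoxyethenyl)aniline (E/Z mixture)
Conditions: MeOCH2PPh3Cl (2.5 equiv), KOtBu (2.4 equiv), THF, 0 °C, 30 min; then 1, 0 °C → rt, 2 h; aq. NaHCO3 work-up, short plug of Et3N-washed SiO2
Reagents that add atoms: (methoxymethyl)triphenylphosphonium chloride, COC[P+](c1ccccc1)(c1ccccc1)c1ccccc1.[Cl-]
Why: Wittig olefination, in which the non-stabilised methoxymethylidene ylide adds to the aldehyde, the excess ylide covers any reversible proton transfer from the weakly acidic NH2, the aryl bromides are inert to ylide and KOtBu at 0 °C, no stereocentre is formed, and the E/Z ratio does not matter because both isomers converge in step 2.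

Step 2
Reactants: 2 2,4-dibromo-6-(2-methoxyethenyl)aniline (E/Z mixture)
Product: 4 3,5,7-tribromoindole, via 3,5,7-tribromo-2-methoxyindoline 3 (not isolated)
Conditions: NBS (1.02 equiv), MeCN, −30 °C, dark, 30 min; then CSA (10 mol %), 0 °C → rt, 1 h; aq. NaHCO3/Na2S2O3 quench
Reagents that add atoms: N-bromosuccinimide (NBS), O=C1CCC(=O)N1Br
Why: Proposed new method: brominative aminocyclisation of an ortho-amino aryl enol ether, in which NBS delivers Br+ to the benzylic carbon (the nucleophilic β-carbon of the enol ether; every ortho and para position of the aniline is blocked, so ring bromination cannot compete), the resulting oxocarbenium carbon is captured by the ortho NH2 in a favoured 5-exo-trig mode to form the N1–C2 bond and close the pyrrole ring as N,O-acetal 3, and acid-catalysed loss of MeOH followed by 3H- to 1H-indole tautomerisation gives 4 with bromine already at C3 and erases the two transient stereocentres of 3; the closest known reaction types are halo-functionalisation of enol ethers (haloglycosylation of glycals), acid-catalysed cyclisation of 2-(2-alkoxyvinyl)anilines to indoles, and halocyclisation of 2-alkynyl- and 2-alkenylanilines.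

## Compound list
1 | 2-amino-3,5-dibromobenzaldehyde | Nc1c(Br)cc(Br)cc1C=O | starting material
2 | 2,4-dibromo-6-(2-methoxyethenyl)aniline (E/Z mixture, used as such) | COC=Cc1cc(Br)cc(Br)c1N | intermediate
3 | 3,5,7-tribromo-2-methoxyindoline (3,5,7-tribromo-2-methoxy-2,3-dihydro-1H-indole; racemic mixture of diastereomers, not isolated) | COC1Nc2c(Br)cc(Br)cc2C1Br | intermediate
4 | 3,5,7-tribromoindole (achiral) | Brc1cc(Br)c2[nH]cc(Br)c2c1 | target

Total step count: 2
Longest linear sequence: 2

## Steps most likely to fail
The route has only two steps, so both are ranked and there is no third step to list.

**Most at risk: step 2 (the proposed new step).**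
- NBS could N-brominate or oxidise the aniline.
- The electron-poor nitrogen could be slow to capture the cation.
- Intermediate 3 could lose HBr instead of MeOH.
- Product 4 could be over-brominated at C2.

The fallback uses known chemistry and separates ring closure from bromination. It sets out from 2. Compound 2 is heated with TsOH·H2O (10 mol %) in wet THF at 60 °C. The enol ether is protonated, and the unmasked arylacetaldehyde condenses with the NH2 group to give 5,7-dibromoindole F1. This is then brominated at C3 by ordinary electrophilic aromatic substitution (NBS, 1.0 equiv, DMF, 0 °C). The fallback comes back to the route at 4. Any 2 that cyclises early on silica or in the flask is carried to 4 in the same way, so it is not lost.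

**Second: step 1.**
- The ylide can be quenched by the NH2 protons.
- The amino aldehyde can self-condense under strong base.
- Compound 2 can cyclise on acidic silica.

The fallback replaces the strongly basic olefination with a mild one-carbon homologation to the alkyne. It sets out from 1. Treatment with dimethyl (1-diazo-2-oxopropyl)phosphonate and K2CO3 in MeOH at rt (Ohira–Bestmann homologation) gives 2,4-dibromo-6-ethynylaniline F2. NaAuCl4·2H2O (3 mol %) in EtOH at rt closes the N1–C2 bond by 5-endo-dig hydroamination and gives 5,7-dibromoindole F1. Bromination with NBS in DMF at 0 °C then brings the fallback back to the route at 4.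

## Further compounds
F1 | step 2 | 5,7-dibromoindole | Brc1cc(Br)c2[nH]ccc2c1
F2 | step 1 | 2,4-dibromo-6-ethynylaniline | C#Cc1cc(Br)cc(Br)c1N
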